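Remark on the chemistry: atoms keep the germacrane numbers of the target (C1–C15) in every intermediate. Compound 1 is taken as the commercial form of L-tartaric acid. Intermediates 13, 17 and 19–27 are carried as mixtures at a carbinol carbon that later becomes a carbonyl group.

## Analysis of the target

The target 37 is a ten-membered carbocycle (C1–C10) bridged by an oxygen between C3 and C10. This bridge makes a 3(2H)-furanone ring (O, C3, C2, C1, C10). An α-methylene-γ-butyrolactone is trans-fused at C6–C7. Five contiguous stereocentres run from C6 to C10 (6R,7S,8S,9R,10S): the C8 and C9 oxygens have the threo pattern of L-tartaric acid, and quaternary C10 carries its oxygen syn to O9 in the extended chain. The C7 side chain (C11) is anti to O8 and syn to O6. The sensitive groups are the α-methylene lactone (a Michael acceptor), the angelate at C9 (it isomerises to the tiglate), the methacrylate at C8, the free allylic alcohol at C15 and the cross-conjugated dienone. The difficulty lies in a medium ring that contains an E C2=C3 bond (held inside the furanone) and a Z C4=C5 bond, next to a quaternary ether carbon. The strategy rests on the ring diene C2=C3–C4=C5: its E,Z pattern is what conrotatory opening of a cis-fused cyclobutene C2–C3=C4–C5 on an eight-membered ring delivers, and the furanone oxygen fixes the sense of rotation.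

## Retrosynthetic reasoning

37 to 30. The two acyl groups, the exocyclic methylene and the free C15 hydroxyl are the most fragile parts and are put on last. The C15 silyl ether is cleaved in the final step, the C9 angelate and C8 methacrylate are attached to diol 34, and the C11 methylene is introduced on the saturated lactone of 30 while C8 and C9 are still tied up as the acetonide. This order keeps ester enolates, acyl migration and Michael addition out of the earlier chemistry.

30 to 29. The bond C2–C5 is re-formed in the retrosynthetic direction, which turns the diene C2=C3–C4=C5 into a cyclobutene and contracts the ten-membered ring to an eight-membered ketone. This is the cut of choice because it removes the medium ring and both alkene geometries at once and creates no stereocentre in the forward sense. The forward reaction only has to break one strained σ bond.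

29 to 28. The cyclobutene is cut at C2–C3 and C4–C5. This gives a cyclooct-2-enone whose C10 oxygen carries the alkyne C3≡C4 as an ynol ether. The three-atom tether C1–C10–O between C2 and C3 makes the first bond formation a five-ring closure, and the carbon bridge C5–C9 allows only the cis ring fusion.

28 to 24. The lactone carbonyl and the C1 ketone are taken back to alcohols. Neither group survives the organolithium step that makes the ynol ether, so both are raised to their final oxidation state only after the alkyne is in place.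

24 to 21 and 16. The O–C3 bond and the alkyne are traced to a 1,2-dichlorovinyl ether on the tertiary C10 oxygen, and C15 to a one-carbon electrophile. The dichlorovinyl ether is a masked ynol ether that tolerates oxidative cleavage, Grignard addition and metathesis. It is installed when C10–OH is the only hydroxyl in the molecule, so no later differentiation from C1–OH is needed.

21 to 20. The C2=C5 bond of the cyclooctene is cut by ring-closing metathesis of a diene with two terminal vinyl groups. The ring is closed at the eight-membered stage, where a cis alkene is natural, and not at the ten-membered stage.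

20 to 16. Both vinyl carbinols (C1–C2 and C5–C6) come from one double addition of a vinyl nucleophile to dialdehyde 18. The dialdehyde arises from 16 by cleavage of two alkenes in one operation. The C6 stereocentre is set here under control of C7 and C8.

16 to 12. The quaternary C10 carbinol is cut at C10–CH3. A methyl nucleophile adds to vinyl ketone 14 under control of the adjacent dioxolane stereocentre C9. The vinyl group serves as the latent C1 aldehyde.

12 to 5. The C7–C11 bond is cut by a Johnson–Claisen rearrangement. It moves the chirality of an allylic carbinol onto C7 and leaves a propenyl group that is later cleaved to the C6 aldehyde.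

5 to 1. The allylic alcohol comes from the C7 aldehyde 3 by a two-carbon olefination and a catalyst-controlled ketone reduction. The dioxolane carbons C8 and C9, with C7 and C10 as the hydroxymethyl arms, are those of the tartrate-derived threitol acetonide 1.

## Alternatives that were turned down

Alternative 1: The furanone and the ten-membered ring are made together from the nine-membered Z-enoate lactone A1, in which the C10 oxygen is acylated by C3 and C10 carries an acetyl group (C1, C2). In the forward key step the lithium enolate at C2 attacks the lactone carbonyl C3, and acid then removes water to give A2. In its favour, the cyclisation of α-acyloxy ketones to 3(2H)-furanones is classical ionic chemistry at low temperature, needs no photochemistry, and both alkene geometries are fixed beforehand. Against it, A1 requires a nine-membered lactone closed onto a tertiary alcohol, which is one of the hardest lactonisations. The enolate step runs beside a base-sensitive Z-enoate that can be deprotonated at C6. A2 still has C12 as a protected alcohol, so the lactone must be built afterwards. On reliability of the bond-forming event itself this route is stronger than the chosen one. The chosen route offers instead a ring closure at the easy eight-membered stage and a key-step product that already holds the lactone.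

Alternative 2: The bond C9–C10 is cut. The seco aldehyde A3 carries a 2-methyl-3-silyloxyfuran, and under MgBr2·OEt2 the methyl-bearing furan carbon adds to the C9 aldehyde to give A4. This closes the carbocycle, creates quaternary C10 and unmasks the furanone in one step. In its favour, the route is convergent, the α-methylene lactone is already present, and A4 has a free C9 hydroxyl ready for the angelate, so fewer steps follow the key step than in the chosen route. Against it, two stereocentres (C9 and C10) are created during a ten-membered ring closure. Chelation to the C8 ether can guide C9, but the face of the flat furan is selected only by the conformation of the forming ring. The chosen route sets C10 early in an acyclic, correctable addition and creates no stereocentre in its key step.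

Alternative 3: The bond C5–C6 is cut. In A5 a Z alkenyl iodide at C5, attached to the finished furanone, is converted by CrCl2 with catalytic NiCl2 into an alkenylchromium that adds to the C6 aldehyde and gives A6. In its favour, this is the best-proven way to close functionalised medium rings and it tolerates the ketone and the ester, so on precedent it is stronger than the chosen key step. Against it, the C6 carbinol is created in the macrocyclisation with uncertain facial control, although the trans lactone depends on it. The aldehyde sits next to the epimerisable C7, and the lactone still has to be closed afterwards. The chosen route has C6 in place before any ring is made, and its key step can only fail by not proceeding, not by giving the wrong isomer.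

Key step: step 23

## Route

Step 1
Reactants: 1 (+)-2,3-O-isopropylidene-L-threitol
Product: 2 [(4S,5S)-5-{[(4-methoxybenzyl)oxy]methyl}-2,2-dimethyl-1,3-dioxolan-4-yl]methanol
Conditions: NaH (1.0 equiv), 4-methoxybenzyl chloride (1.0 equiv), Bu4NI (cat.), THF/DMF, 0 °C to rt
Reagents that add atoms: 4-methoxybenzyl chloride, COc1ccc(CCl)cc1
Why: Williamson etherification; the two hydroxyls of the C2-symmetric diol are equivalent, so monoalkylation gives one constitutional isomer and leaves C8 and C9 untouched.

Step 2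
Reactants: 2 [(4S,5S)-5-{[(4-methoxybenzyl)oxy]methyl}-2,2-dimethyl-1,3-dioxolan-4-yl]methanol
Product: 3 (4R,5S)-5-{[(4-methoxybenzyl)oxy]methyl}-2,2-dimethyl-1,3-dioxolane-4-carbaldehyde
Conditions: Dess–Martin periodinane, NaHCO3, CH2Cl2, 0 °C to rt
Reagents that add atoms: none
Why: Dess–Martin oxidation of the primary alcohol to the C7 aldehyde under buffered conditions; the trans-dioxolane aldehyde is the thermodynamically preferred epimer, so C8 is not at risk.

Step 3
Reactants: 3 (4R,5S)-5-{[(4-methoxybenzyl)oxy]methyl}-2,2-dimethyl-1,3-dioxolane-4-carbaldehyde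
Product: 4 (E)-4-[(4S,5S)-5-{[(4-methoxybenzyl)oxy]methyl}-2,2-dimethyl-1,3-dioxolan-4-yl]but-3-en-2-one
Conditions: Ph3P=CHC(O)CH3 (1.2 equiv), CH2Cl2, rt
Reagents that add atoms: 1-(triphenylphosphoranylidene)propan-2-one, CC(=O)C=P(c1ccccc1)(c1ccccc1)c1ccccc1
Why: Wittig olefination with a stabilised ylide gives the E enone and brings in C6.

Step 4
Reactants: 4 (E)-4-[(4S,5S)-5-{[(4-methoxybenzyl)oxy]methyl}-2,2-dimethyl-1,3-dioxolan-4-yl]but-3-en-2-one
Product: 5 (2S,3E)-4-[(4S,5S)-5-{[(4-methoxybenzyl)oxy]methyl}-2,2-dimethyl-1,3-dioxolan-4-yl]but-3-en-2-ol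
Conditions: (R)-2-methyl-CBS-oxazaborolidine (0.2 equiv), catecholborane (1.5 equiv), toluene, −78 °C
Reagents that add atoms: none
Why: Corey–Bakshi–Shibata reduction; the (R)-oxazaborolidine treats the alkenyl group as the large and methyl as the small substituent and should give the (S)-carbinol by 1,2-reduction under catalyst control.

Step 5
Reactants: 5 (2S,3E)-4-[(4S,5S)-5-{[(4-methoxybenzyl)oxy]methyl}-2,2-dimethyl-1,3-dioxolan-4-yl]but-3-en-2-ol
Product: 8 ethyl (3S,4E)-3-[(4S,5S)-5-{[(4-methoxybenzyl)oxy]methyl}-2,2-dimethyl-1,3-dioxolan-4-yl]hex-4-enoate, via mixed orthoester 6 (not isolated), via ketene acetal 7 (not isolated)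
Conditions: MeC(OEt)3 (8 equiv), EtCO2H (0.1 equiv), 135 °C, EtOH distilled off
Reagents that add atoms: triethyl orthoacetate, CCOC(C)(OCC)OCC
Why: Johnson–Claisen rearrangement through a chair transition state with the carbinol methyl equatorial; suprafacial 1,3-chirality transfer from the (S)-carbinol sets C7 (S), forms C7–C11 and leaves an E propenyl group as the latent C6 aldehyde.

Step 6
Reactants: 8 ethyl (3S,4E)-3-[(4S,5S)-5-{[(4-methoxybenzyl)oxy]methyl}-2,2-dimethyl-1,3-dioxolan-4-yl]hex-4-enoate
Product: 9 (3S,4E)-3-[(4S,5S)-5-{[(4-methoxybenzyl)oxy]methyl}-2,2-dimethyl-1,3-dioxolan-4-yl]hex-4-en-1-ol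
Conditions: LiAlH4, THF, 0 °C
Reagents that add atoms: none
Why: Hydride reduction of the ester to the C12 alcohol; C12 is kept at the alcohol level because no ester survives the alkoxide and organolithium steps 13 and 18.

Step 7
Reactants: 9 (3S,4E)-3-[(4S,5S)-5-{[(4-methoxybenzyl)oxy]methyl}-2,2-dimethyl-1,3-dioxolan-4-yl]hex-4-en-1-ol
Product: 10 triethyl{[(3S,4E)-3-[(4S,5S)-5-{[(4-methoxybenzyl)oxy]methyl}-2,2-dimethyl-1,3-dioxolan-4-yl]hex-4-en-1-yl]oxy}silane
Conditions: Et3SiCl, imidazole, CH2Cl2, 0 °C
Reagents that add atoms: chlorotriethylsilane, CC[Si](Cl)(CC)CC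
Why: Standard silylation of a primary alcohol; the triethylsilyl ether is stable to base and organometallics and is removed by fluoride in step 19.

Step 8
Reactants: 10 triethyl{[(3S,4E)-3-[(4S,5S)-5-{[(4-methoxybenzyl)oxy]methyl}-2,2-dimethyl-1,3-dioxolan-4-yl]hex-4-en-1-yl]oxy}silane
Product: 11 [(4S,5S)-2,2-dimethyl-5-{(3S,4E)-1-[(triethylsilyl)oxy]hex-4-en-3-yl}-1,3-dioxolan-4-yl]methanol
Conditions: DDQ, CH2Cl2/pH 7 phosphate buffer, 0 °C
Reagents that add atoms: none
Why: Oxidative cleavage of the 4-methoxybenzyl ether; the buffer protects the silyl ether and the acetonide.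

Step 9
Reactants: 11 [(4S,5S)-2,2-dimethyl-5-{(3S,4E)-1-[(triethylsilyl)oxy]hex-4-en-3-yl}-1,3-dioxolan-4-yl]methanol
Product: 12 (4R,5S)-2,2-dimethyl-5-{(3S,4E)-1-[(triethylsilyl)oxy]hex-4-en-3-yl}-1,3-dioxolane-4-carbaldehyde
Conditions: Dess–Martin periodinane, NaHCO3, CH2Cl2, 0 °C to rt
Reagents that add atoms: none
Why: Dess–Martin oxidation to the C10 aldehyde, as in step 2.

Step 10
Reactants: 12 (4R,5S)-2,2-dimethyl-5-{(3S,4E)-1-[(triethylsilyl)oxy]hex-4-en-3-yl}-1,3-dioxolane-4-carbaldehyde
Product: 13 1-[(4S,5S)-2,2-dimethyl-5-{(3S,4E)-1-[(triethylsilyl)oxy]hex-4-en-3-yl}-1,3-dioxolan-4-yl]prop-2-en-1-ol (both carbinol epimers)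
Conditions: CH2=CHMgBr, THF, −78 °C
Reagents that add atoms: vinylmagnesium bromide, C=C[Mg]Br
Why: Grignard addition brings in C1 as a vinyl carbon; the carbinol configuration is irrelevant because it is oxidised in the next step.

Step 11
Reactants: 13 1-[(4S,5S)-2,2-dimethyl-5-{(3S,4E)-1-[(triethylsilyl)oxy]hex-4-en-3-yl}-1,3-dioxolan-4-yl]prop-2-en-1-ol
Product: 14 1-[(4R,5S)-2,2-dimethyl-5-{(3S,4E)-1-[(triethylsilyl)oxy]hex-4-en-3-yl}-1,3-dioxolan-4-yl]prop-2-en-1-one
Conditions: Dess–Martin periodinane, NaHCO3, CH2Cl2, 0 °C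
Reagents that add atoms: none
Why: Dess–Martin oxidation of the allylic alcohol to the vinyl ketone, which is used at once.

Step 12
Reactants: 14 1-[(4R,5S)-2,2-dimethyl-5-{(3S,4E)-1-[(triethylsilyl)oxy]hex-4-en-3-yl}-1,3-dioxolan-4-yl]prop-2-en-1-one
Product: 15 (2R)-2-[(4R,5S)-2,2-dimethyl-5-{(3S,4E)-1-[(triethylsilyl)oxy]hex-4-en-3-yl}-1,3-dioxolan-4-yl]but-3-en-2-ol
Conditions: MeLi, THF, −78 °C
Reagents that add atoms: methyllithium, [Li]C
Why: 1,2-Addition of methyllithium under Felkin–Anh (non-chelation) control: attack anti to the C9–O bond of the weakly coordinating dioxolane puts the new hydroxyl syn to O9 along the C8–C9–C10–C1 chain, which is the target configuration at quaternary C10.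

Step 13
Reactants: 15 (2R)-2-[(4R,5S)-2,2-dimethyl-5-{(3S,4E)-1-[(triethylsilyl)oxy]hex-4-en-3-yl}-1,3-dioxolan-4-yl]but-3-en-2-ol
Product: 16 (4R,5S)-4-[(2R)-2-{[(E)-1,2-dichloroethenyl]oxy}but-3-en-2-yl]-2,2-dimethyl-5-{(3S,4E)-1-[(triethylsilyl)oxy]hex-4-en-3-yl}-1,3-dioxolane
Conditions: KH (1.5 equiv), THF, 0 °C; ClCH=CCl2 (1.2 equiv), 0 °C to rt
Reagents that add atoms: trichloroethylene, ClC=C(Cl)Cl
Why: The tertiary potassium alkoxide adds anti to dichloroacetylene formed in the flask and gives the E dichlorovinyl ether, a robust masked ynol ether that supplies C3 and C4; the ether is kept at or below room temperature and is not stored.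

Step 14
Reactants: 16 (4R,5S)-4-[(2R)-2-{[(E)-1,2-dichloroethenyl]oxy}but-3-en-2-yl]-2,2-dimethyl-5-{(3S,4E)-1-[(triethylsilyl)oxy]hex-4-en-3-yl}-1,3-dioxolane
Product: 18 (2S)-2-{[(E)-1,2-dichloroethenyl]oxy}-2-[(4R,5S)-2,2-dimethyl-5-{(2R)-1-oxo-4-[(triethylsilyl)oxy]butan-2-yl}-1,3-dioxolan-4-yl]propanal, via tetraol 17 (not isolated)
Conditions: OsO4 (2 mol %), NaIO4 (5 equiv), 2,6-lutidine (4 equiv), 1,4-dioxane/H2O 3:1, rt
Reagents that add atoms: sodium periodate, [Na+].[O-]I(=O)(=O)=O; osmium tetroxide, O=[Os](=O)(=O)=O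
Why: Lemieux–Johnson cleavage of the vinyl and the propenyl group in one operation gives the C1 and C6 aldehydes; the dichlorovinyl ether is trisubstituted, hindered and deactivated by two chlorines and should not react, and lutidine limits epimerisation at C7.

Step 15
Reactants: 18 (2S)-2-{[(E)-1,2-dichloroethenyl]oxy}-2-[(4R,5S)-2,2-dimethyl-5-{(2R)-1-oxo-4-[(triethylsilyl)oxy]butan-2-yl}-1,3-dioxolan-4-yl]propanal
Product: 19 (3R,4S)-4-[(4S,5R)-5-{(2R)-2-{[(E)-1,2-dichloroethenyl]oxy}-3-hydroxypent-4-en-2-yl}-2,2-dimethyl-1,3-dioxolan-4-yl]-6-[(triethylsilyl)oxy]hex-1-en-3-ol (both epimers at the pentenyl carbinol, C1)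
Conditions: CH2=CHMgBr (3 equiv), THF, −78 °C
Reagents that add atoms: vinylmagnesium bromide, C=C[Mg]Br
Why: Double Grignard addition brings in C2 and C5; at C6, Felkin–Anh attack anti to the C8 branch on C7 and 1,3-anti induction from O8 reinforce each other and should give the 6R carbinol (hydroxyl syn to the C11 branch), while the C1 carbinol forms as a mixture that is erased in step 21.

Step 16
Reactants: 19 (3R,4S)-4-[(4S,5R)-5-{(2R)-2-{[(E)-1,2-dichloroethenyl]oxy}-3-hydroxypent-4-en-2-yl}-2,2-dimethyl-1,3-dioxolan-4-yl]-6-[(triethylsilyl)oxy]hex-1-en-3-ol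
Product: 20 tris(triethylsilyl) ether of 19 (C1–O, C6–O and C12–O silylated; diene with C10 dichlorovinyl ether)
Conditions: Et3SiOTf (2.4 equiv), 2,6-lutidine, CH2Cl2, −78 °C
Reagents that add atoms: triethylsilyl trifluoromethanesulfonate, CC[Si](CC)(CC)OS(=O)(=O)C(F)(F)F
Why: Silylation of both secondary allylic alcohols, including the hindered C1 hydroxyl, so that no free hydroxyl is present in the metathesis and organolithium steps.

Step 17
Reactants: 20 tris(triethylsilyl) ether of 19
Product: 21 (Z)-cyclooctene of C1, C2, C5–C10 with 1-OSiEt3 (both epimers), 6-OSiEt3, 7-(2-triethylsilyloxyethyl), 8,9-O-isopropylidene, 10-methyl and 10-O-[(E)-1,2-dichloroethenyl]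
Conditions: second-generation Grubbs catalyst RuCl2(=CHPh)(PCy3)(H2IMes) (10 mol %), CH2Cl2 (1 mM), 40 °C
Reagents that add atoms: none
Why: Ring-closing metathesis of two monosubstituted alkenes forms the Z C2=C5 bond of the eight-membered ring with loss of ethene; the chlorinated enol ether is inert to the ruthenium carbene, whereas a free ynol ether would not be, so the alkyne is unmasked only after this step.

Step 18
Reactants: 21 (Z)-cyclooctene with 10-O-[(E)-1,2-dichloroethenyl]
Product: 24 (Z)-cyclooctene with 10-O–C≡C–CH2OSi(iPr)3 and three triethylsilyl ethers, via lithium alkoxyacetylide 22 (not isolated), via lithium propargylic alkoxide 23 (not isolated)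
Conditions: n-BuLi (2.4 equiv), THF, −78 to −40 °C; (CH2O)n, −78 to 0 °C; iPr3SiCl, imidazole, DMF, 0 °C to rt
Reagents that add atoms: formaldehyde (as paraformaldehyde), C=O; chlorotriisopropylsilane, CC(C)[Si](Cl)(C(C)C)C(C)C
Why: Dehydrochlorination and chlorine–lithium exchange turn the dichlorovinyl ether into the lithium alkoxyacetylide (the standard ynol ether synthesis), which adds to formaldehyde to form C4–C15; the primary alkoxide is silylated in the same flask, and the substrate holds no ester or ketone at this point.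

Step 19
Reactants: 24 (Z)-cyclooctene with 10-O–C≡C–CH2OSi(iPr)3 and three triethylsilyl ethers
Product: 25 1,6,12-triol with 10-O–C≡C–CH2OSi(iPr)3
Conditions: Bu4NF (3.3 equiv), THF, −20 to 0 °C
Reagents that add atoms: none
Why: Fluoride cleaves the three triethylsilyl ethers far faster than the primary triisopropylsilyl ether, and the basic medium spares the acid-labile ynol ether.

Step 20
Reactants: 25 1,6,12-triol with 10-O–C≡C–CH2OSi(iPr)3
Product: 27 trans-fused 12,6-lactone with free C1 hydroxyl, via lactol 26 (not isolated)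
Conditions: PhI(OAc)2 (2.3 equiv), TEMPO (0.2 equiv), CH2Cl2/pH 7 phosphate buffer, 0 °C to rt
Reagents that add atoms: none
Why: Oxoammonium oxidation is selective for the primary C12 alcohol; the aldehyde is trapped by the C6 hydroxyl as a five-membered lactol and oxidised on to the γ-lactone, and the buffer keeps acetic acid away from the ynol ether.

Step 21
Reactants: 27 trans-fused 12,6-lactone with free C1 hydroxyl
Product: 28 cyclooct-2-enone with 12,6-lactone, 8,9-O-isopropylidene and 10-O–C≡C–CH2OSi(iPr)3
Conditions: Dess–Martin periodinane, NaHCO3, CH2Cl2, 0 °C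
Reagents that add atoms: none
Why: Dess–Martin oxidation of both C1 epimers of the allylic alcohol converges on one enone; the product is kept cold because a tertiary ynol ether can lose its alkyl group by a retro-ene path on heating.

Step 22
Reactants: 28 cyclooct-2-enone with 10-O–C≡C–CH2OSi(iPr)3
Product: 29 (2S,5R)-tricyclic cyclobutene: four-membered ring C2–C3=C4–C5 cis-fused to the eight-membered C1 ketone, with oxygen bridge C3–O–C10
Conditions: hν (350 nm, Pyrex), degassed MeCN (2 mM), 0 °C, stopped before full conversion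
Reagents that add atoms: none
Why: Intramolecular enone–alkyne [2+2] photocycloaddition through the enone triplet: C2–C3 forms first as a five-ring closure (rule of five), then C4–C5, with the oxygen-bearing alkyne carbon on the enone α-carbon as in head-to-tail additions of electron-rich partners. The bridge C5–C9 joins C2 and C10 on one face of the new five-membered ring, so only the cis-fused cyclobutene can form. The reaction type is established for carbon-tethered alkynes, and the oxygen-tethered ynol ether is a new substrate for it.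

Step 23
Reactants: 29 (2S,5R)-tricyclic cyclobutene
Product: 30 furanone-bridged (2E,4Z)-cyclodecadiene with saturated 12,6-lactone, 8,9-O-isopropylidene and 15-OSi(iPr)3
Conditions: toluene (degassed, base-washed glass), BHT (cat.), 110 °C
Reagents that add atoms: none
Why: Thermally allowed four-electron conrotatory electrocyclic opening of the cyclobutene: the σ bond C2–C5, shared by the four- and the eight-membered ring, breaks and C2=C3 and C4=C5 form. The closest known reaction type is the thermal opening of cis-bicyclo[6.2.0]dec-9-enes from enone–alkyne photoadducts to cis,trans-cyclodeca-1,3-dienes, and of bicyclo[3.2.0]hept-5-enes to 1-vinylcyclopentenes. No ring is closed by bond formation: the ten-membered carbocycle arises by merging the four- and eight-membered rings, and the new C2=C3 bond completes the furanone. No stereocentre is created; C2 and C5 are lost and their cis relationship passes into the alkene geometries. The five-membered ring O–C3–C2–C1–C10 can hold only a cis C2=C3 bond, so C1 must rotate outward, and conrotation then turns C6 on C5 inward and gives the Z C4=C5 bond with C3 and C6 cis, as in 37. The other conrotatory sense would need a trans double bond in a five-membered ring and the disrotatory modes are forbidden, so the torquoselectivity is secured by the oxygen bridge together with the cis fusion of 29. Strain of the doubly fused cyclobutene, the donor oxygen on C3 with the acyl group on C2 (a push–pull arrangement) and the gain of the vinylogous ester should offset the inward rotation of the alkyl substituent.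

Step 24
Reactants: 30 furanone-bridged (2E,4Z)-cyclodecadiene with saturated lactone
Product: 33 11(13)-methylene lactone with 8,9-O-isopropylidene and 15-OSi(iPr)3, via Mannich base 31 (not isolated), via ammonium iodide 32 (not isolated)
Conditions: LiN(iPr)2 (1.1 equiv), THF, −78 °C; (Me2N=CH2)I, −78 to 0 °C; MeI, MeOH, rt; NaHCO3 (aq)/CH2Cl2, rt
Reagents that add atoms: N,N-dimethylmethyleneiminium iodide, C=[N+](C)C.[I-]
Why: Eschenmoser methylenation: kinetic deprotonation of the unhindered lactone CH2 (the C1 ketone has no α-hydrogen, C10 being quaternary and C2 vinylic), Mannich reaction, quaternisation and elimination give C11=C13.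

Step 25
Reactants: 33 11(13)-methylene lactone with 8,9-O-isopropylidene
Product: 34 8,9-diol with 15-OSi(iPr)3
Conditions: AcOH/H2O 4:1, 45 °C
Reagents that add atoms: none
Why: Acid hydrolysis of the trans-fused dioxolane; the primary triisopropylsilyl ether and the vinylogous ester tolerate aqueous acetic acid.

Step 26
Reactants: 34 8,9-diol with 15-OSi(iPr)3
Product: 35 8-methacrylate with free C9 hydroxyl
Conditions: methacrylic anhydride (1.2 equiv), Et3N, DMAP (cat.), CH2Cl2, −20 to 0 °C
Reagents that add atoms: methacrylic anhydride, C=C(C)C(=O)OC(=O)C(C)=C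
Why: Acylation goes to the less hindered C8 hydroxyl; the C9 hydroxyl is shielded by quaternary C10.

Step 27
Reactants: 35 8-methacrylate with free C9 hydroxyl
Product: 36 8-methacrylate 9-angelate with 15-OSi(iPr)3
Conditions: angelic acid (3 equiv), 2,4,6-trichlorobenzoyl chloride (3 equiv), Et3N, toluene, rt; then 35, 75 °C
Reagents that add atoms: angelic acid, C/C=C(/C)C(=O)O
Why: Yamaguchi-type esterification through the mixed anhydride without a nucleophilic catalyst, the usual way to acylate hindered alcohols with angelic acid while keeping the Z geometry.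

Step 28
Reactants: 36 8-methacrylate 9-angelate with 15-OSi(iPr)3
Product: 37 (4Z,6R,7S,8S,9R,10S)-9-(angeloyloxy)-15-hydroxy-8-(methacryloyloxy)-1-oxo-3,10-epoxygermacra-2,4,11(13)-trien-12,6-olide
Conditions: HF·pyridine, pyridine/THF, 0 °C to rt
Reagents that add atoms: none
Why: Buffered fluoride cleavage of the primary silyl ether; the conditions are not basic, so the esters do not migrate and the methylene lactone is not attacked.

## Compound list

1 | (+)-2,3-O-isopropylidene-L-threitol, [(4S,5S)-2,2-dimethyl-1,3-dioxolane-4,5-diyl]dimethanol | CC1(C)O[C@@H](CO)[C@H](CO)O1 | starting material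
2 | [(4S,5S)-5-{[(4-methoxybenzyl)oxy]methyl}-2,2-dimethyl-1,3-dioxolan-4-yl]methanol | CC1(C)O[C@@H](CO)[C@H](COCc2ccc(OC)cc2)O1 | intermediate
3 | (4R,5S)-5-{[(4-methoxybenzyl)oxy]methyl}-2,2-dimethyl-1,3-dioxolane-4-carbaldehyde | CC1(C)O[C@@H](C=O)[C@H](COCc2ccc(OC)cc2)O1 | intermediate
4 | (E)-4-[(4S,5S)-5-{[(4-methoxybenzyl)oxy]methyl}-2,2-dimethyl-1,3-dioxolan-4-yl]but-3-en-2-one | CC1(C)O[C@@H](/C=C/C(C)=O)[C@H](COCc2ccc(OC)cc2)O1 | intermediate
5 | (2S,3E)-4-[(4S,5S)-5-{[(4-methoxybenzyl)oxy]methyl}-2,2-dimethyl-1,3-dioxolan-4-yl]but-3-en-2-ol | CC1(C)O[C@@H](/C=C/[C@H](C)O)[C@H](COCc2ccc(OC)cc2)O1 | intermediate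
6 | mixed orthoester: diethyl (2S,3E)-4-[(4S,5S)-5-{[(4-methoxybenzyl)oxy]methyl}-2,2-dimethyl-1,3-dioxolan-4-yl]but-3-en-2-yl orthoacetate | CC1(C)O[C@@H](/C=C/[C@H](C)OC(C)(OCC)OCC)[C@H](COCc2ccc(OC)cc2)O1 | intermediate
7 | ketene acetal: 1-ethoxyethenyl ether of 5 | CC1(C)O[C@@H](/C=C/[C@H](C)OC(=C)OCC)[C@H](COCc2ccc(OC)cc2)O1 | intermediate
8 | ethyl (3S,4E)-3-[(4S,5S)-5-{[(4-methoxybenzyl)oxy]methyl}-2,2-dimethyl-1,3-dioxolan-4-yl]hex-4-enoate | CC1(C)O[C@@H]([C@H](/C=C/C)CC(=O)OCC)[C@H](COCc2ccc(OC)cc2)O1 | intermediate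
9 | (3S,4E)-3-[(4S,5S)-5-{[(4-methoxybenzyl)oxy]methyl}-2,2-dimethyl-1,3-dioxolan-4-yl]hex-4-en-1-ol | CC1(C)O[C@@H]([C@H](/C=C/C)CCO)[C@H](COCc2ccc(OC)cc2)O1 | intermediate
10 | triethyl{[(3S,4E)-3-[(4S,5S)-5-{[(4-methoxybenzyl)oxy]methyl}-2,2-dimethyl-1,3-dioxolan-4-yl]hex-4-en-1-yl]oxy}silane | CC1(C)O[C@@H]([C@H](/C=C/C)CCO[Si](CC)(CC)CC)[C@H](COCc2ccc(OC)cc2)O1 | intermediate
11 | [(4S,5S)-2,2-dimethyl-5-{(3S,4E)-1-[(triethylsilyl)oxy]hex-4-en-3-yl}-1,3-dioxolan-4-yl]methanol | CC1(C)O[C@@H]([C@H](/C=C/C)CCO[Si](CC)(CC)CC)[C@H](CO)O1 | intermediate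
12 | (4R,5S)-2,2-dimethyl-5-{(3S,4E)-1-[(triethylsilyl)oxy]hex-4-en-3-yl}-1,3-dioxolane-4-carbaldehyde | CC1(C)O[C@@H]([C@H](/C=C/C)CCO[Si](CC)(CC)CC)[C@H](C=O)O1 | intermediate
13 | 1-[(4S,5S)-2,2-dimethyl-5-{(3S,4E)-1-[(triethylsilyl)oxy]hex-4-en-3-yl}-1,3-dioxolan-4-yl]prop-2-en-1-ol, both carbinol epimers | CC1(C)O[C@@H]([C@H](/C=C/C)CCO[Si](CC)(CC)CC)[C@H](C(O)C=C)O1 | intermediate
14 | 1-[(4R,5S)-2,2-dimethyl-5-{(3S,4E)-1-[(triethylsilyl)oxy]hex-4-en-3-yl}-1,3-dioxolan-4-yl]prop-2-en-1-one | CC1(C)O[C@@H]([C@H](/C=C/C)CCO[Si](CC)(CC)CC)[C@H](C(=O)C=C)O1 | intermediate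
15 | (2R)-2-[(4R,5S)-2,2-dimethyl-5-{(3S,4E)-1-[(triethylsilyl)oxy]hex-4-en-3-yl}-1,3-dioxolan-4-yl]but-3-en-2-ol | CC1(C)O[C@@H]([C@H](/C=C/C)CCO[Si](CC)(CC)CC)[C@H]([C@](C)(O)C=C)O1 | intermediate
16 | (4R,5S)-4-[(2R)-2-{[(E)-1,2-dichloroethenyl]oxy}but-3-en-2-yl]-2,2-dimethyl-5-{(3S,4E)-1-[(triethylsilyl)oxy]hex-4-en-3-yl}-1,3-dioxolane | CC1(C)O[C@@H]([C@H](/C=C/C)CCO[Si](CC)(CC)CC)[C@H]([C@](C)(O/C(Cl)=C\Cl)C=C)O1 | intermediate
17 | tetraol: 16 with the vinyl and the propenyl C=C bonds each converted into a vicinal diol (new carbinols as mixtures, C7–C10 as in 16) | CC1(C)O[C@@H]([C@H](C(O)C(C)O)CCO[Si](CC)(CC)CC)[C@H]([C@](C)(O/C(Cl)=C\Cl)C(O)CO)O1 | intermediate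
18 | (2S)-2-{[(E)-1,2-dichloroethenyl]oxy}-2-[(4R,5S)-2,2-dimethyl-5-{(2R)-1-oxo-4-[(triethylsilyl)oxy]butan-2-yl}-1,3-dioxolan-4-yl]propanal | CC1(C)O[C@@H]([C@H](C=O)CCO[Si](CC)(CC)CC)[C@H]([C@](C)(O/C(Cl)=C\Cl)C=O)O1 | intermediate
19 | (3R,4S)-4-[(4S,5R)-5-{(2R)-2-{[(E)-1,2-dichloroethenyl]oxy}-3-hydroxypent-4-en-2-yl}-2,2-dimethyl-1,3-dioxolan-4-yl]-6-[(triethylsilyl)oxy]hex-1-en-3-ol, both epimers at C1 | CC1(C)O[C@@H]([C@H]([C@H](O)C=C)CCO[Si](CC)(CC)CC)[C@H]([C@](C)(O/C(Cl)=C\Cl)C(O)C=C)O1 | intermediate
20 | tris(triethylsilyl) ether of 19 (C1–O, C6–O, C12–O), both epimers at C1 | CC1(C)O[C@@H]([C@H]([C@H](O[Si](CC)(CC)CC)C=C)CCO[Si](CC)(CC)CC)[C@H]([C@](C)(O/C(Cl)=C\Cl)C(O[Si](CC)(CC)CC)C=C)O1 | intermediate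
21 | (Z)-cyclooctene (ring C1, C2, C5–C10): 1-OSiEt3 (both epimers), 6-OSiEt3, 7-(2-triethylsilyloxyethyl), 8,9-O-isopropylidene, 10-methyl, 10-O-[(E)-1,2-dichloroethenyl]; C6–C10 arranged as in 37 | CC1(C)O[C@H]2[C@@H](CCO[Si](CC)(CC)CC)[C@H](O[Si](CC)(CC)CC)/C=C\C(O[Si](CC)(CC)CC)[C@@](C)(O/C(Cl)=C\Cl)[C@@H]2O1 | intermediate
22 | lithium alkoxyacetylide: 21 with 10-O–C≡C–Li in place of the dichlorovinyl ether | CC1(C)O[C@H]2[C@@H](CCO[Si](CC)(CC)CC)[C@H](O[Si](CC)(CC)CC)/C=C\C(O[Si](CC)(CC)CC)[C@@](C)(OC#C[Li])[C@@H]2O1 | intermediate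
23 | lithium propargylic alkoxide: 10-O–C≡C–CH2OLi | CC1(C)O[C@H]2[C@@H](CCO[Si](CC)(CC)CC)[C@H](O[Si](CC)(CC)CC)/C=C\C(O[Si](CC)(CC)CC)[C@@](C)(OC#CC[O-])[C@@H]2O1.[Li+] | intermediate
24 | (Z)-cyclooctene as 21 with 10-O–C≡C–CH2OSi(iPr)3 (ynol ether) | CC1(C)O[C@H]2[C@@H](CCO[Si](CC)(CC)CC)[C@H](O[Si](CC)(CC)CC)/C=C\C(O[Si](CC)(CC)CC)[C@@](C)(OC#CCO[Si](C(C)C)(C(C)C)C(C)C)[C@@H]2O1 | intermediate
25 | 1,6,12-triol: (Z)-cyclooctene with 1-OH (both epimers), 6-OH, 7-(2-hydroxyethyl), 8,9-O-isopropylidene, 10-methyl, 10-O–C≡C–CH2OSi(iPr)3 | CC1(C)O[C@H]2[C@@H](CCO)[C@H](O)/C=C\C(O)[C@@](C)(OC#CCO[Si](C(C)C)(C(C)C)C(C)C)[C@@H]2O1 | intermediate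
26 | lactol: 25 with C12 as cyclic hemiacetal on O6 (anomers, C1 epimers) | CC1(C)O[C@H]2[C@H]3CC(O)O[C@@H]3/C=C\C(O)[C@@](C)(OC#CCO[Si](C(C)C)(C(C)C)C(C)C)[C@@H]2O1 | intermediate
27 | hydroxy lactone: trans-fused 12,6-γ-lactone on the (Z)-cyclooctene, 1-OH (both epimers), 8,9-O-isopropylidene, 10-O–C≡C–CH2OSi(iPr)3 | CC1(C)O[C@H]2[C@H]3CC(=O)O[C@@H]3/C=C\C(O)[C@@](C)(OC#CCO[Si](C(C)C)(C(C)C)C(C)C)[C@@H]2O1 | intermediate
28 | cyclooct-2-enone (C1 ketone, Z C2=C5) with trans-fused 12,6-lactone, 8,9-O-isopropylidene, 10-methyl and 10-O–C≡C–CH2OSi(iPr)3; C6–C10 arranged as in 37 | CC1(C)O[C@H]2[C@H]3CC(=O)O[C@@H]3/C=C\C(=O)[C@@](C)(OC#CCO[Si](C(C)C)(C(C)C)C(C)C)[C@@H]2O1 | intermediate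
29 | (2S,5R)-tricyclic cyclobutene: four-membered ring C2–C3=C4–C5 cis-fused (H2 and H5 syn) to the eight-membered C1 ketone, oxygen bridge C3–O–C10, 4-CH2OSi(iPr)3, 12,6-lactone, 8,9-O-isopropylidene; C6–C10 arranged as in 37 | CC1(C)O[C@H]2[C@H]3CC(=O)O[C@@H]3[C@H]3C(CO[Si](C(C)C)(C(C)C)C(C)C)=C4O[C@](C)(C(=O)[C@@H]34)[C@@H]2O1 | intermediate
30 | (4Z)-15-(triisopropylsilyloxy)-8,9-O-isopropylidene-1-oxo-3,10-epoxygermacra-2,4-dien-12,6-olide; C6–C10 arranged as in 37 | CC1(C)O[C@H]2[C@H]3CC(=O)O[C@@H]3/C=C(/CO[Si](C(C)C)(C(C)C)C(C)C)C3=CC(=O)[C@@](C)(O3)[C@@H]2O1 | intermediate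
31 | Mannich base: 30 with 11-(dimethylaminomethyl) (C11 epimers) | CC1(C)O[C@H]2[C@H]3C(CN(C)C)C(=O)O[C@@H]3/C=C(/CO[Si](C(C)C)(C(C)C)C(C)C)C3=CC(=O)[C@@](C)(O3)[C@@H]2O1 | intermediate
32 | ammonium iodide: 30 with 11-(trimethylammoniomethyl), iodide | CC1(C)O[C@H]2[C@H]3C(C[N+](C)(C)C)C(=O)O[C@@H]3/C=C(/CO[Si](C(C)C)(C(C)C)C(C)C)C3=CC(=O)[C@@](C)(O3)[C@@H]2O1.[I-] | intermediate
33 | (4Z)-15-(triisopropylsilyloxy)-8,9-O-isopropylidene-1-oxo-3,10-epoxygermacra-2,4,11(13)-trien-12,6-olide | CC1(C)O[C@H]2[C@H]3C(=C)C(=O)O[C@@H]3/C=C(/CO[Si](C(C)C)(C(C)C)C(C)C)C3=CC(=O)[C@@](C)(O3)[C@@H]2O1 | intermediate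
34 | (4Z)-8,9-dihydroxy-15-(triisopropylsilyloxy)-1-oxo-3,10-epoxygermacra-2,4,11(13)-trien-12,6-olide | O[C@H]1[C@H]2C(=C)C(=O)O[C@@H]2/C=C(/CO[Si](C(C)C)(C(C)C)C(C)C)C2=CC(=O)[C@@](C)(O2)[C@@H]1O | intermediate
35 | (4Z)-9-hydroxy-8-(methacryloyloxy)-15-(triisopropylsilyloxy)-1-oxo-3,10-epoxygermacra-2,4,11(13)-trien-12,6-olide | C=C(C)C(=O)O[C@H]1[C@H]2C(=C)C(=O)O[C@@H]2/C=C(/CO[Si](C(C)C)(C(C)C)C(C)C)C2=CC(=O)[C@@](C)(O2)[C@@H]1O | intermediate
36 | (4Z)-9-(angeloyloxy)-8-(methacryloyloxy)-15-(triisopropylsilyloxy)-1-oxo-3,10-epoxygermacra-2,4,11(13)-trien-12,6-olide | C=C(C)C(=O)O[C@H]1[C@H]2C(=C)C(=O)O[C@@H]2/C=C(/CO[Si](C(C)C)(C(C)C)C(C)C)C2=CC(=O)[C@@](C)(O2)[C@@H]1OC(=O)/C(C)=C\C | intermediate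
37 | (4Z,6R,7S,8S,9R,10S)-9-(angeloyloxy)-15-hydroxy-8-(methacryloyloxy)-1-oxo-3,10-epoxygermacra-2,4,11(13)-trien-12,6-olide (CNP0359568.2) | C=C(C)C(=O)O[C@H]1[C@H]2C(=C)C(=O)O[C@@H]2/C=C(/CO)C2=CC(=O)[C@@](C)(O2)[C@@H]1OC(=O)/C(C)=C\C | target

## Step count and least certain steps

Total: 28 steps. Longest linear sequence: 28 steps (the route is fully linear from 1).

Step 23 (key step). The most likely failure is that the opening is too slow at temperatures the strained enol ether tolerates, because the C6 substituent must rotate inward, which is the sterically unfavourable sense. Decomposition or a non-concerted cleavage could then compete and erode the C4=C5 geometry. Fallback: the same C2–C5 bond is broken by a stepwise ionic route. Treating 29 with Me2AlCl in CH2Cl2 at −78 to −20 °C activates the C1 ketone, so that the bond cleaves heterolytically to an aluminium enolate at C2 and an oxocarbenium ion delocalised over C3–C5; this is the retro direction of a Ficini-type cycloaddition. Collapse gives 30 directly, with the C4=C5 geometry then resting on the ring and not on orbital symmetry. The fallback sets out from 29 and returns at 30 without new compounds.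

Step 22. The excited enone may leave by other channels: Z/E isomerisation of the cyclooctenone followed by unselective ground-state addition, electron transfer from the electron-rich ynol ether, or a secondary 1,3-acyl shift of the β,γ-unsaturated ketone product on over-irradiation. Fallback: the cyclobutene is made in the ground state by a Lewis-acid-catalysed stepwise [2+2] cycloaddition (Ficini type, established for silyl ynol ethers and enones) with AgNTf2 (10 mol %) in CH2Cl2 at −40 °C. The nucleophilic alkyne carbon C4 adds to the enone β-carbon C5 and the enolate carbon C2 closes onto C3, which is the same regiochemistry. It sets out from 28 and returns at 29 without new compounds.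

Step 17. Ring closure may lose to oligomerisation by cross-metathesis, because both alkenes are allylic silyl ethers, one lies next to quaternary C10, and an eight-membered ring is costly to close. Fallback: a temporary silicon tether. Diol 19 is treated with iPr2SiCl2 and imidazole in DMF to give the cyclic silylene F1, which holds the two vinyl groups together. Metathesis with the same ruthenium catalyst gives the bridged cyclooctene F2, Bu4NF removes the silylene and the C12 silyl ether to give triol F3, and Et3SiOTf with 2,6-lutidine returns to 21.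

Step 12. Facial selectivity at C10 may be poor, or the sense may be reversed if the dioxolane oxygen chelates lithium. Fallback: the order of the two nucleophiles is exchanged, so that the same sense of induction then works in favour. Aldehyde 12 is treated with MeMgBr to give the secondary alcohol F4, Dess–Martin oxidation gives the methyl ketone F5, and addition of CH2=CHMgBr (with MgBr2·OEt2 in CH2Cl2 if chelation proves to be the controlling mode) returns to 15.

Step 15. Facial selectivity at C6 may be insufficient, and the dialdehyde may epimerise at C7 before it reacts. Fallback: substrate control is replaced by catalyst control. Zn(CH=CH2)2 with a chiral amino alcohol ligand (3-exo-morpholinoisoborneol) in toluene at 0 °C adds vinyl to both aldehydes of 18 with the ligand setting the new carbinols, under non-basic conditions. It sets out from 18 and returns at 19 without new compounds.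

## Further compounds

F0 | step 23 | none | none
F0 | step 22 | none | none
F1 | step 17 | cyclic diisopropylsilylene of diol 19 (O1–Si–O6 bridge, nine-membered ring; both epimers at C1) | CC1(C)O[C@H]2[C@@H](CCO[Si](CC)(CC)CC)[C@@H](C=C)O[Si](C(C)C)(C(C)C)OC(C=C)[C@@](C)(O/C(Cl)=C\Cl)[C@@H]2O1
F2 | step 17 | silylene-bridged (Z)-cyclooctene from F1 (C2=C5 closed; both epimers at C1) | CC1(C)O[C@H]2[C@@H](CCO[Si](CC)(CC)CC)[C@H]3/C=C\C(O[Si](C(C)C)(C(C)C)O3)[C@@](C)(O/C(Cl)=C\Cl)[C@@H]2O1
F3 | step 17 | 1,6,12-triol of the (Z)-cyclooctene with 10-O-[(E)-1,2-dichloroethenyl] (both epimers at C1) | CC1(C)O[C@H]2[C@@H](CCO)[C@H](O)/C=C\C(O)[C@@](C)(O/C(Cl)=C\Cl)[C@@H]2O1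
F4 | step 12 | 1-[(4S,5S)-2,2-dimethyl-5-{(3S,4E)-1-[(triethylsilyl)oxy]hex-4-en-3-yl}-1,3-dioxolan-4-yl]ethanol (both carbinol epimers) | CC1(C)O[C@@H]([C@H](/C=C/C)CCO[Si](CC)(CC)CC)[C@H](C(C)O)O1
F5 | step 12 | 1-[(4R,5S)-2,2-dimethyl-5-{(3S,4E)-1-[(triethylsilyl)oxy]hex-4-en-3-yl}-1,3-dioxolan-4-yl]ethanone | CC1(C)O[C@@H]([C@H](/C=C/C)CCO[Si](CC)(CC)CC)[C@H](C(C)=O)O1
F0 | step 15 | none | none
A1 | alternative 1 | nine-membered Z-enoate lactone (C10–O–C3(=O)) with C10 acetyl, 8,9-O-isopropylidene, 6-OTBS, 15-OTBS and C12 as 4-methoxybenzyl ether | CC1(C)O[C@H]2[C@@H](C(=C)COCc3ccc(OC)cc3)[C@H](O[Si](C)(C)C(C)(C)C)/C=C(/CO[Si](C)(C)C(C)(C)C)C(=O)O[C@](C)(C(C)=O)[C@@H]2O1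
A2 | alternative 1 | furanone-bridged ten-membered carbocycle, lactone masked | CC1(C)O[C@H]2[C@@H](C(=C)COCc3ccc(OC)cc3)[C@H](O[Si](C)(C)C(C)(C)C)/C=C(/CO[Si](C)(C)C(C)(C)C)C3=CC(=O)[C@@](C)(O3)[C@@H]2O1
A3 | alternative 2 | seco C9 aldehyde with 8-O-(4-methoxybenzyl), α-methylene lactone and 2-methyl-3-(tert-butyldimethylsilyloxy)furan at C4 | COc1ccc(CO[C@H](C=O)[C@H]2C(=C)C(=O)O[C@@H]2/C=C(/CO[Si](C)(C)C(C)(C)C)c2cc(O[Si](C)(C)C(C)(C)C)c(C)o2)cc1
A4 | alternative 2 | bridged macrocycle with free C9 hydroxyl | COc1ccc(CO[C@H]2[C@H]3C(=C)C(=O)O[C@@H]3/C=C(/CO[Si](C)(C)C(C)(C)C)C3=CC(=O)[C@@](C)(O3)[C@@H]2O)cc1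
A5 | alternative 3 | seco C6 aldehyde with (Z)-C5 alkenyl iodide on the finished furanone, C12 methyl ester and 8,9-O-isopropylidene | I/C=C(/CO[Si](C)(C)C(C)(C)C)C1=CC(=O)[C@@](C)(O1)[C@@H]1OC(C)(C)O[C@H]1[C@@H](CC(=O)OC)C=O
A6 | alternative 3 | bridged macrocycle with C6 hydroxyl and C12 ester | CC1(C)O[C@H]2[C@@H](CC(=O)OC)[C@H](O)/C=C(/CO[Si](C)(C)C(C)(C)C)C3=CC(=O)[C@@](C)(O3)[C@@H]2O1
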